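**Retrosynthetic overview**
1. Glaucolide K ⇐ late epoxidation of the (E)-C4=C5 olefin, C1 acetylation, oxidative lactonization (C6–O/C12), C8 methacryloylation and C8 reduction of ten-membered enone 16.
2. 16 ⇐ seven-to-ten ring expansion of keto mesylate 14: alkyne–ketone cyclization (C7–C8 and C11–C13 bonds, transient cyclopentane) followed by Grob fragmentation of the C4–C8 bond with loss of the C5 mesylate.
3. 14 ⇐ cuprate methylation (C10), chelate-controlled C4 methylation/C5 mesylation, and aldol union (C4–C5) of enone 4 with alkynyl aldehyde 10.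
4. 4 ⇐ cyclohepta-1,3-diene (singlet oxygen, asymmetric Kornblum–DeLaMare); 10 ⇐ crotonaldehyde + a silyl propargyl ether (asymmetric alkynylation, oxidative cleavage).
5. Ring order: seven-membered carbocycle (bought) → transient cyclopentane (bicyclo[5.3.0]) → ten-membered ring → butenolide → epoxide.

Assumption: C1–C15 are germacrane locants of the target, TBS = tert-butyldimethylsilyl, and in the catalyst-controlled steps 1, 3 and 10 the catalyst antipode named is taken to be the one that gives the drawn enantiomer (otherwise its antipode is used).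

**Route**

Step 1
Reactants: 1 cyclohepta-1,3-diene
Product: 3 (S)-4-hydroxycyclohept-2-en-1-one, via bicyclic endoperoxide 2 (not isolated)
Conditions: O2, visible light, tetraphenylporphyrin (0.5 mol %), CH2Cl2, −20 °C; then 9-O-acetylcupreidine (10 mol %), CH2Cl2, 25 °C
Reagents that add atoms: dioxygen O=O
Why: Singlet-oxygen [4+2] cycloaddition gives the meso endoperoxide, and the chiral-base-catalysed Kornblum–DeLaMare rearrangement removes one of the two enantiotopic bridgehead protons, so the catalyst sets the C1 carbinol centre.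

Step 2
Reactants: 3 (S)-4-hydroxycyclohept-2-en-1-one
Product: 4 (S)-4-(TBS-oxy)cyclohept-2-en-1-one
Conditions: TBSCl, imidazole, CH2Cl2, 25 °C
Reagents that add atoms: tert-butyldimethylsilyl chloride CC(C)(C)[Si](C)(C)Cl
Why: Standard imidazole-mediated silylation of a secondary alcohol, with no stereocentre touched.

Step 3
Reactants: 5 (E)-but-2-enal; 6 trimethyl(prop-2-yn-1-yloxy)silane
Product: 8 (R,E)-hept-5-en-2-yne-1,4-diol, via trimethylsilyl ether 7 (not isolated)
Conditions: Me2Zn (3 equiv), (S,S)-ProPhenol (10 mol %), toluene, 4 °C; aq. NH4Cl; then K2CO3, MeOH, 25 °C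
Reagents that add atoms: none
Why: Zinc–ProPhenol-catalysed asymmetric alkynylation of the enal delivers the alkynylzinc to one aldehyde face and so sets the future C6 carbinol centre, and methanolysis then removes the labile trimethylsilyl ether.

Step 4
Reactants: 8 (R,E)-hept-5-en-2-yne-1,4-diol
Product: 9 (R,E)-1,4-bis(TBS-oxy)hept-5-en-2-yne
Conditions: TBSCl (2.5 equiv), imidazole, DMF, 25 °C
Reagents that add atoms: tert-butyldimethylsilyl chloride CC(C)(C)[Si](C)(C)Cl
Why: Bis-silylation of both hydroxyls with retention of configuration.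

Step 5
Reactants: 9 (R,E)-1,4-bis(TBS-oxy)hept-5-en-2-yne
Product: 10 (S)-2,5-bis(TBS-oxy)pent-3-ynal
Conditions: OsO4 (2 mol %), NaIO4 (4 equiv), 2,6-lutidine, dioxane/H2O 3:1, 25 °C; used at once
Reagents that add atoms: sodium periodate [Na+].[O-]I(=O)(=O)=O (oxygen delivered through OsO4)
Why: Lemieux–Johnson cleavage, in which OsO4 dihydroxylates the alkene in preference to the alkyne and periodate cleaves the diol, leaving the alpha-silyloxy centre untouched.

Step 6
Reactants: 4 (S)-4-(TBS-oxy)cyclohept-2-en-1-one; 10 (S)-2,5-bis(TBS-oxy)pent-3-ynal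
Product: 11 aldol adduct (C4–C5 bond; 5R,6S; both C4 epimers)
Conditions: LiN(iPr)2 (1.05 equiv), THF, −78 °C; then 10, −78 °C, 10 min; aq. NH4Cl
Reagents that add atoms: none
Why: Kinetic alpha-prime deprotonation of the enone and aldol addition with Felkin–Anh attack on the alpha-silyloxy aldehyde give the 5,6-anti carbinol; the C4 epimer ratio is irrelevant because C4 is re-enolised in step 7.

Step 7
Reactants: 11 aldol adduct
Product: 13 C4-methyl C5-mesylate enone, via lithium alkoxide 12 (not isolated)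
Conditions: LiN(iPr)2 (2.2 equiv), THF, −78 → −40 °C; MeI, DMPU, −78 → −40 °C; then MsCl, −40 → 0 °C
Reagents that add atoms: iodomethane CI; methanesulfonyl chloride CS(=O)(=O)Cl
Why: Fráter–Seebach-type alkylation in which iodomethane attacks C4 of the lithium-chelated alkoxide–enolate opposite the C6-bearing substituent, placing the C4 methyl anti to the C5 oxygen (both C4 epimers of 11 converge), and the alkoxide is mesylated cold in the same flask before retro-aldol or silyl migration can occur.

Step 8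
Reactants: 13 C4-methyl C5-mesylate enone
Product: 14 keto mesylate (2R,5S,6S)-cycloheptanone
Conditions: Me2CuLi (from MeLi and CuI, 1.5 equiv), Et2O, −78 °C; aq. NH4Cl
Reagents that add atoms: lithium dimethylcuprate [Li+].C[Cu-]C
Why: Gilman cuprate conjugate addition occurs anti to the adjacent C1 silyloxy group and gives the trans C10-methyl/C1-oxygen relationship, while the unactivated alkyne and the hindered secondary mesylate are inert at −78 °C.

Step 9
Reactants: 14 keto mesylate
Product: 16 ten-membered (4E)-enone with exocyclic C7=C11 alkene, via bicyclic zinc alkoxide 15 (not isolated)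
Conditions: AcOCH2ZnBr·LiCl (2 equiv, from BrCH2OAc, Zn dust, LiCl, THF), Ni(cod)2 (10 mol %, zerovalent nickel), THF, 0 → 25 °C; then DMPU, 50 °C
Reagents that add atoms: (acetoxymethyl)zinc bromide CC(=O)OC[Zn]Br (made in the flask from bromomethyl acetate CC(=O)OCBr)
Why: Proposed new method: nickel-catalysed acyloxymethylative alkyne–ketone cyclization telescoped with Grob fragmentation; zerovalent nickel couples the tethered alkyne and the zinc-activated C8 ketone by oxidative cyclization (5-exo, C7–C8 bond), AcOCH2ZnBr (no beta-hydrogen, so no hydride transfer) transmetallates the oxanickelacycle and C–C reductive elimination places the acetoxymethyl group on C11 syn to the new C7–C8 bond (fixing the tetrasubstituted alkene geometry), and the cis-fused zinc alkoxide 15 then expels the antiperiplanar C5 mesylate with cleavage of the C4–C8 ring-fusion bond, the cis C4-methyl/C5-mesylate relationship translating stereospecifically into the (E)-C4=C5 olefin of the ten-membered ring; the closest known reactions are the nickel-catalysed alkylative cyclization of ynals with organozinc reagents and the sequenced Barbier cyclization/Grob fragmentation of keto mesylates through samarium alkoxides.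

Step 10
Reactants: 16 ten-membered enone
Product: 17 (8S)-allylic alcohol
Conditions: (R)-2-methyl-CBS-oxazaborolidine (20 mol %), catecholborane (1.5 equiv), toluene, −78 °C
Reagents that add atoms: none
Why: Corey–Bakshi–Shibata reduction, in which the oxazaborolidine differentiates the bulky tetrasubstituted alkenyl group (C7) from the C9 methylene, so reagent control gives the (8S)-alcohol; catecholborane at −78 °C leaves the acetate and the trisubstituted alkene alone.

Step 11
Reactants: 17 (8S)-allylic alcohol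
Product: 18 C8 methacrylate
Conditions: methacryloyl chloride, iPr2NEt, DMAP (cat.), CH2Cl2, 0 °C
Reagents that add atoms: methacryloyl chloride C=C(C)C(Cl)=O
Why: DMAP-catalysed acylation of the only free hydroxyl with retention at C8.

Step 12
Reactants: 18 C8 methacrylate
Product: 19 C1,C6,C12-triol
Conditions: HF·pyridine, pyridine, THF, 0 → 25 °C
Reagents that add atoms: none
Why: Fluoride-mediated global desilylation under buffered acidic conditions, which keep the acetate and methacrylate in place and avoid base-induced acyl migration.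

Step 13
Reactants: 19 C1,C6,C12-triol
Product: 21 butenolide with free C1 hydroxyl, via lactol 20 (not isolated)
Conditions: TEMPO (20 mol %), PhI(OAc)2 (2.5 equiv), CH2Cl2, 25 °C
Reagents that add atoms: none
Why: TEMPO/PhI(OAc)2 oxidation is selective for the primary allylic alcohol; the resulting (Z)-gamma-hydroxy enal closes onto the cis-disposed C6 hydroxyl and the lactol is oxidised on to the butenolide (oxidative lactonization) with C6 unchanged.

Step 14
Reactants: 21 butenolide with free C1 hydroxyl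
Product: 22 4,5-olefin precursor (1,13-diacetate)
Conditions: Ac2O, pyridine, DMAP (cat.), CH2Cl2, 0 °C
Reagents that add atoms: acetic anhydride CC(=O)OC(C)=O
Why: DMAP-catalysed acetylation of the remaining secondary C1 alcohol with retention.

Step 15
Reactants: 22 4,5-olefin precursor
Product: 23 glaucolide K
Conditions: mCPBA, NaHCO3, CH2Cl2, 0 °C
Reagents that add atoms: 3-chloroperoxybenzoic acid OOC(=O)c1cccc(Cl)c1
Why: Prilezhaev epoxidation attacks only the electron-rich trisubstituted (E)-alkene (butenolide and methacrylate alkenes are electron-poor) from the exposed outer face of the ten-membered ring, giving stereospecifically the trans (4R,5R)-epoxide as in related 6,12-germacranolides.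

**Compound list**

1 | cyclohepta-1,3-diene | C1=CC=CCCC1 | starting material
2 | 6,7-dioxabicyclo[3.2.2]non-8-ene (meso endoperoxide) | O1O[C@@H]2CCC[C@H]1C=C2 | intermediate
3 | (S)-4-hydroxycyclohept-2-en-1-one | O=C1C=C[C@@H](O)CCC1 | intermediate
4 | (S)-4-(tert-butyldimethylsilyloxy)cyclohept-2-en-1-one | O=C1C=C[C@@H](O[Si](C)(C)C(C)(C)C)CCC1 | intermediate
5 | (E)-but-2-enal (crotonaldehyde) | C/C=C/C=O | starting material
6 | trimethyl(prop-2-yn-1-yloxy)silane | C#CCO[Si](C)(C)C | starting material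
7 | (R,E)-1-(trimethylsilyloxy)hept-5-en-2-yn-4-ol | C/C=C/[C@@H](O)C#CCO[Si](C)(C)C | intermediate
8 | (R,E)-hept-5-en-2-yne-1,4-diol | C/C=C/[C@@H](O)C#CCO | intermediate
9 | (R,E)-1,4-bis(tert-butyldimethylsilyloxy)hept-5-en-2-yne | C/C=C/[C@@H](O[Si](C)(C)C(C)(C)C)C#CCO[Si](C)(C)C(C)(C)C | intermediate
10 | (S)-2,5-bis(tert-butyldimethylsilyloxy)pent-3-ynal | O=C[C@@H](O[Si](C)(C)C(C)(C)C)C#CCO[Si](C)(C)C(C)(C)C | intermediate
11 | (4S)-4-(TBS-oxy)-7-[(1R,2S)-2,5-bis(TBS-oxy)-1-hydroxypent-3-yn-1-yl]cyclohept-2-en-1-one, both C7 epimers | O=C1C=C[C@@H](O[Si](C)(C)C(C)(C)C)CCC1[C@@H](O)[C@@H](O[Si](C)(C)C(C)(C)C)C#CCO[Si](C)(C)C(C)(C)C | intermediate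
12 | lithium alkoxide of (4S,7R)-4-(TBS-oxy)-7-[(1R,2S)-2,5-bis(TBS-oxy)-1-hydroxypent-3-yn-1-yl]-7-methylcyclohept-2-en-1-one | O=C1C=C[C@@H](O[Si](C)(C)C(C)(C)C)CC[C@]1(C)[C@@H](O[Li])[C@@H](O[Si](C)(C)C(C)(C)C)C#CCO[Si](C)(C)C(C)(C)C | intermediate
13 | (4S,7R)-4-(TBS-oxy)-7-methyl-7-[(1R,2S)-2,5-bis(TBS-oxy)-1-(methylsulfonyloxy)pent-3-yn-1-yl]cyclohept-2-en-1-one | O=C1C=C[C@@H](O[Si](C)(C)C(C)(C)C)CC[C@]1(C)[C@@H](OS(C)(=O)=O)[C@@H](O[Si](C)(C)C(C)(C)C)C#CCO[Si](C)(C)C(C)(C)C | intermediate
14 | (2R,5S,6S)-5-(TBS-oxy)-2,6-dimethyl-2-[(1R,2S)-2,5-bis(TBS-oxy)-1-(methylsulfonyloxy)pent-3-yn-1-yl]cycloheptan-1-one | O=C1C[C@H](C)[C@@H](O[Si](C)(C)C(C)(C)C)CC[C@]1(C)[C@@H](OS(C)(=O)=O)[C@@H](O[Si](C)(C)C(C)(C)C)C#CCO[Si](C)(C)C(C)(C)C | intermediate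
15 | bromozinc alkoxide of the cis-fused bicyclo[5.3.0]decan-8-ol (C8–O, C4-methyl, C5-mesylate and C6-OTBS on one face; exocyclic C7=C11 alkene with CH2OAc cis to C8 and CH2OTBS cis to C6; C1-OTBS and C10-methyl as in 14) | Br[Zn]O[C@@]12C[C@H](C)[C@@H](O[Si](C)(C)C(C)(C)C)CC[C@]1(C)[C@@H](OS(C)(=O)=O)[C@@H](O[Si](C)(C)C(C)(C)C)/C2=C(/COC(C)=O)CO[Si](C)(C)C(C)(C)C | intermediate
16 | (3R,4E,8S,9S)-2-[1-acetoxy-3-(TBS-oxy)propan-2-ylidene]-3,8-bis(TBS-oxy)-5,9-dimethylcyclodec-4-en-1-one (CH2OAc cis to the ring carbonyl) | O=C1C[C@H](C)[C@@H](O[Si](C)(C)C(C)(C)C)CC/C(C)=C/[C@@H](O[Si](C)(C)C(C)(C)C)/C1=C(/COC(C)=O)CO[Si](C)(C)C(C)(C)C | intermediate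
17 | (1S,3R,4E,8S,9S)-2-[1-acetoxy-3-(TBS-oxy)propan-2-ylidene]-3,8-bis(TBS-oxy)-5,9-dimethylcyclodec-4-en-1-ol (CH2OAc cis to C1) | O[C@H]1C[C@H](C)[C@@H](O[Si](C)(C)C(C)(C)C)CC/C(C)=C/[C@@H](O[Si](C)(C)C(C)(C)C)/C1=C(/COC(C)=O)CO[Si](C)(C)C(C)(C)C | intermediate
18 | methacrylate ester of 17 at the C1 (germacrane C8) oxygen | C=C(C)C(=O)O[C@H]1C[C@H](C)[C@@H](O[Si](C)(C)C(C)(C)C)CC/C(C)=C/[C@@H](O[Si](C)(C)C(C)(C)C)/C1=C(/COC(C)=O)CO[Si](C)(C)C(C)(C)C | intermediate
19 | triol from 18 (free hydroxyls at germacrane C1, C6 and C12; 13-acetate and 8-methacrylate retained) | C=C(C)C(=O)O[C@H]1C[C@H](C)[C@@H](O)CC/C(C)=C/[C@@H](O)/C1=C(/COC(C)=O)CO | intermediate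
20 | lactol (12-hydroxy-12,6-cyclic hemiacetal, C12 epimers) of the C12 aldehyde from 19 | C=C(C)C(=O)O[C@H]1C[C@H](C)[C@@H](O)CC/C(C)=C/[C@H]2OC(O)C(COC(C)=O)=C12 | intermediate
21 | (1S,4E,6R,8S,10S)-13-acetoxy-1-hydroxy-8-(methacryloyloxy)germacra-4,7(11)-dien-12,6-olide | C=C(C)C(=O)O[C@H]1C[C@H](C)[C@@H](O)CC/C(C)=C/[C@H]2OC(=O)C(COC(C)=O)=C12 | intermediate
22 | (1S,4E,6R,8S,10S)-1,13-diacetoxy-8-(methacryloyloxy)germacra-4,7(11)-dien-12,6-olide | C=C(C)C(=O)O[C@H]1C[C@H](C)[C@@H](OC(C)=O)CC/C(C)=C/[C@H]2OC(=O)C(COC(C)=O)=C12 | intermediate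
23 | glaucolide K, (1S,4R,5R,6S,8S,10S)-1,13-diacetoxy-4,5-epoxy-8-(methacryloyloxy)germacr-7(11)-en-12,6-olide | C=C(C)C(=O)O[C@H]1C[C@H](C)[C@@H](OC(C)=O)CC[C@@]2(C)O[C@@H]2[C@H]2OC(=O)C(COC(C)=O)=C12 | target

**Totals and risk**

Total steps: 15. Longest linear sequence: 13 steps (steps 3 to 15, from 5 and 6).

The three steps most likely to fail:

Step 9 (the proposed new cascade; the ketone may be too poor a partner for nickel, or the zinc alkoxide may not fragment). Fallback with known chemistry, setting out from 14 and coming back at 16: the divalent titanium alkoxide reagent made from Ti(OiPr)4 and two equivalents of iPrMgCl (Et2O, −78 to −30 °C) couples alkyne and ketone to an oxatitanacycle, and cleavage of the C11–Ti bond with I2 gives the cis-fused bicyclic iodo alcohol F1. Stille coupling of F1 with Bu3SnCH2OH (Pd(PPh3)4, a zerovalent palladium catalyst, dioxane, 80 °C) gives the hydroxymethyl diol F2. Ac2O/pyridine acetylates only the primary hydroxyl to give the hydroxy acetate mesylate F3. KN(SiMe3)2 (THF, −78 to 0 °C) then effects the classical Wharton–Grob fragmentation of this 1,3-hydroxy mesylate to 16.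

Step 10 (reagent control may be eroded by the congested ten-membered ketone). Fallback setting out from 16 and coming back at 18: substrate-controlled Luche reduction (NaBH4, CeCl3·7H2O, MeOH, −78 °C), which is expected to attack from the ring periphery; if this gives the epimeric (8R)-alcohol F4, Mitsunobu esterification with methacrylic acid (PPh3, DIAD, THF, 0 °C) inverts C8 and installs the methacrylate in one operation to give 18.

Step 15 (the peracid may attack the wrong face of the olefin). Fallback setting out from 22 and coming back at 23: replace substrate control by reagent control with a chiral dioxirane (Shi epoxidation: fructose-derived ketone catalyst or its enantiomer, Oxone, K2CO3 buffer, MeCN/dimethoxymethane/H2O, 0 °C), which is well suited to trans-trisubstituted olefins; this fallback makes no new compound (F0).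

Further compounds
F1 | step 9 | cis-fused bicyclo[5.3.0]decan-8-ol from 14 with exocyclic C7=C11 alkene bearing iodine (cis to C8) and CH2OTBS (cis to C6); C5 mesylate, C1/C6 OTBS, C4/C10 methyls as in 15 | O[C@@]12C[C@H](C)[C@@H](O[Si](C)(C)C(C)(C)C)CC[C@]1(C)[C@@H](OS(C)(=O)=O)[C@@H](O[Si](C)(C)C(C)(C)C)/C2=C(/I)CO[Si](C)(C)C(C)(C)C
F2 | step 9 | hydroxymethyl analogue of F1 (CH2OH in place of iodine; tertiary C8 alcohol and primary C13 alcohol) | O[C@@]12C[C@H](C)[C@@H](O[Si](C)(C)C(C)(C)C)CC[C@]1(C)[C@@H](OS(C)(=O)=O)[C@@H](O[Si](C)(C)C(C)(C)C)/C2=C(/CO)CO[Si](C)(C)C(C)(C)C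
F3 | step 9 | C13 acetate of F2 (free tertiary C8 alcohol; protonated form of 15) | O[C@@]12C[C@H](C)[C@@H](O[Si](C)(C)C(C)(C)C)CC[C@]1(C)[C@@H](OS(C)(=O)=O)[C@@H](O[Si](C)(C)C(C)(C)C)/C2=C(/COC(C)=O)CO[Si](C)(C)C(C)(C)C
F4 | step 10 | (1R,3R,4E,8S,9S)-epimer of 17 (germacrane 8R alcohol) | O[C@@H]1C[C@H](C)[C@@H](O[Si](C)(C)C(C)(C)C)CC/C(C)=C/[C@@H](O[Si](C)(C)C(C)(C)C)/C1=C(/COC(C)=O)CO[Si](C)(C)C(C)(C)C
F0 | step 15 | none | none
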